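Ring C of the central flavan-3-ol is built first and the two fisetinidol units are attached last. Ring C of the central unit is closed at C3–C4 by an aminocatalytic oxa-Michael/aldol condensation: a ring A salicylaldehyde, whose phenol oxygen is O1 and whose formyl carbon is C4, meets a cinnamaldehyde that supplies C2, C3 and a sacrificial formyl group. In one operation the step forms O1–C2 with catalyst control and closes the pyran ring between C3 and C4. It exploits the ortho relationship of O1 and C4 on ring A and leaves a C3=C4 alkene that, after decarbonylation, is hydroborated to the 2,3-trans carbinol. Acid-catalysed capture of two flavan-4-yl cations at C6 and C8 completes the triflavanoid.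

Key step: step 3

Remark: (2R,3R)-(+)-fustin is taken as a purchasable natural product; atom numbers are flavan numbers of the central unit (rings A, B, C), and the target is read as fisetinidol-(4α→6)-[fisetinidol-(4α→8)]-4'-O-methyl-(+)-catechin, all upper units (2R,3S,4S), central unit (2R,3S).

Step 1
Reactants: 1 2,4,6-trihydroxybenzaldehyde
Product: 2 2,4-bis(benzyloxy)-6-hydroxybenzaldehyde
Conditions: BnBr (2.1 equiv), K2CO3, DMF, rt
Reagents that add atoms: benzyl bromide, BrCc1ccccc1
Why: Williamson etherification in which the para hydroxyl and one ortho hydroxyl are alkylated while the remaining ortho hydroxyl, hydrogen-bonded to the formyl group, should stay free at this stoichiometry.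

Step 2
Reactants: 3 3-(benzyloxy)-4-methoxybenzaldehyde; 4 (triphenylphosphoranylidene)acetaldehyde
Product: 5 (E)-3-[3-(benzyloxy)-4-methoxyphenyl]prop-2-enal
Conditions: toluene, 80 °C, 1.1 equiv of 4
Reagents that add atoms: none
Why: Wittig olefination with a stabilized ylide, which should give the (E)-enal, the slight excess of ylide limiting a second homologation.

Step 3
Reactants: 2 2,4-bis(benzyloxy)-6-hydroxybenzaldehyde; 5 (E)-3-[3-(benzyloxy)-4-methoxyphenyl]prop-2-enal
Product: 8 (2R)-5,7-bis(benzyloxy)-2-[3-(benzyloxy)-4-methoxyphenyl]-2H-chromene-3-carbaldehyde, via oxa-Michael enamine 6 (not isolated), via aldol adduct 7 (not isolated)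
Conditions: (S)-2-[diphenyl(trimethylsilyloxy)methyl]pyrrolidine (20 mol%), 2-nitrobenzoic acid (20 mol%), 4 Å molecular sieves, toluene, rt
Reagents that add atoms: none
Why: The secondary amine condenses with enal 5 to an (E)-iminium ion, the chelated phenol oxygen of 2 adds to its β-carbon (future C2) to give enamine 6, the enamine carbon (future C3) attacks the neighbouring formyl carbon (future C4) in an intramolecular aldol addition to 7, and loss of water with hydrolysis of the iminium ion releases 8 and the catalyst. The closest known reaction type is the diarylprolinol silyl ether catalysed oxa-Michael/aldol condensation of salicylaldehydes with cinnamaldehydes to 2-aryl-2H-chromene-3-carbaldehydes. Ring C is closed by the C3–C4 aldol bond in a 6-(enolexo)-exo-trig mode. The only new stereocenter, C2, is under catalyst control: the diphenyl(silyloxy)methyl group of the (S)-catalyst shields one face of the s-trans iminium ion so that oxygen should add to the Si face of the β-carbon, which corresponds to (2R). The step needs enantioselectivity and selectivity for a single phenol; the first is secured when irreversible dehydration outruns the retro-oxa-Michael reaction (acid co-catalyst, molecular sieves), the second by benzyl protection of all other phenols so that only the hydroxyl ortho to the formyl group can both add and cyclize.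

Step 4
Reactants: 8 (2R)-5,7-bis(benzyloxy)-2-[3-(benzyloxy)-4-methoxyphenyl]-2H-chromene-3-carbaldehyde
Product: 9 (2S)-5,7-bis(benzyloxy)-2-[3-(benzyloxy)-4-methoxyphenyl]-2H-chromene
Conditions: RhCl(PPh3)3 (1.05 equiv), degassed toluene, 80 °C, dark
Reagents that add atoms: none
Why: Tsuji–Wilkinson decarbonylation, in which oxidative addition of the formyl C–H bond to monovalent rhodium, CO de-insertion and C–H reductive elimination replace the formyl group by hydrogen without touching C2, whose descriptor changes from R to S only because the CIP rank of C3 drops.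

Step 5
Reactants: 9 (2S)-5,7-bis(benzyloxy)-2-[3-(benzyloxy)-4-methoxyphenyl]-2H-chromene
Product: 11 (2R,3S)-5,7-bis(benzyloxy)-2-[3-(benzyloxy)-4-methoxyphenyl]chroman-3-ol, via flavan-3-ylborane 10 (not isolated)
Conditions: BH3·THF, THF, 0 °C to rt; then NaOH (aq), H2O2, 0 °C
Reagents that add atoms: borane–tetrahydrofuran complex, [BH3-][O+]1CCCC1 (boron of 10); hydrogen peroxide, OO (oxygen of 11)
Why: Hydroboration–oxidation in which borane should add syn across C3=C4 from the face opposite the C2 aryl group with boron on C3, the carbon remote from the electron-rich ring A, and oxidation with retention then gives the 2,3-trans (3S) alcohol.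

Step 6
Reactants: 11 (2R,3S)-5,7-bis(benzyloxy)-2-[3-(benzyloxy)-4-methoxyphenyl]chroman-3-ol
Product: 12 4'-O-methyl-(+)-catechin, (2R,3S)-2-(3-hydroxy-4-methoxyphenyl)chromane-3,5,7-triol
Conditions: H2 (1 atm), Pd(OH)2/C, THF–MeOH, rt
Reagents that add atoms: none
Why: Catalytic hydrogenolysis of the three benzyl ethers, under which the cyclic C2–O1 ether of flavan-3-ols is expected to survive and no stereocenter is touched.

Step 7
Reactants: 13 (+)-fustin, (2R,3R)-2-(3,4-dihydroxyphenyl)-3,7-dihydroxychroman-4-one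
Product: 14 (+)-mollisacacidin, (2R,3S,4R)-2-(3,4-dihydroxyphenyl)chromane-3,4,7-triol
Conditions: NaBH4, EtOH, 0 °C to rt; dilute AcOH work-up
Reagents that add atoms: none
Why: Borohydride reduction of the C4 ketone, where axial hydride delivery to the half-chair with equatorial C2 aryl and C3 hydroxyl should give mainly the equatorial, 3,4-trans (4R) alcohol; the C4 configuration is in any case erased in step 8.

Step 8
Reactants: 12 4'-O-methyl-(+)-catechin; 14 (+)-mollisacacidin (2.5–3 equiv, added in portions)
Product: 18 fisetinidol-(4α→6)-[fisetinidol-(4α→8)]-4'-O-methyl-(+)-catechin, via fisetinidol-4-yl cation 15 (not isolated), via (4α→8) mono-adduct 16 (not isolated), via (4α→6) mono-adduct 17 (not isolated)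
Conditions: 0.1 M HCl (aq)–1,4-dioxane, rt, N2; Sephadex LH-20 (EtOH)
Reagents that add atoms: none
Why: Biomimetic acid-catalysed flavan-3,4-diol condensation (SN1 Friedel–Crafts alkylation), in which ionization of the benzylic 4-OH of 14 gives cation 15 stabilized by the para 7-OH, the phloroglucinol-type ring A of 12 captures it at C8 and at C6 (both free positions are substituted, so no regiochemical choice remains), and attack anti to the C3 hydroxyl of the 2,3-trans cation should set each new C4 center 3,4-trans (4α, 4S).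

Compound list
1 | 2,4,6-trihydroxybenzaldehyde | O=Cc1c(O)cc(O)cc1O | starting material
2 | 2,4-bis(benzyloxy)-6-hydroxybenzaldehyde | O=Cc1c(O)cc(OCc2ccccc2)cc1OCc1ccccc1 | intermediate
3 | 3-(benzyloxy)-4-methoxybenzaldehyde | COc1ccc(C=O)cc1OCc1ccccc1 | starting material
4 | (triphenylphosphoranylidene)acetaldehyde | O=CC=P(c1ccccc1)(c1ccccc1)c1ccccc1 | starting material
5 | (E)-3-[3-(benzyloxy)-4-methoxyphenyl]prop-2-enal | COc1ccc(/C=C/C=O)cc1OCc1ccccc1 | intermediate
6 | oxa-Michael enamine: (E)-enamine of the catalyst with 3-[3-(benzyloxy)-4-methoxyphenyl]-3-[3,5-bis(benzyloxy)-2-formylphenoxy]propanal, ether carbon configured as C2 of 8 | COc1ccc([C@H](/C=C/N2CCC[C@H]2C(c2ccccc2)(c2ccccc2)O[Si](C)(C)C)Oc2cc(OCc3ccccc3)cc(OCc3ccccc3)c2C=O)cc1OCc1ccccc1 | intermediate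
7 | aldol adduct: 5,7-bis(benzyloxy)-2-[3-(benzyloxy)-4-methoxyphenyl]-4-hydroxychromane-3-carbaldehyde, C2 as in 8, C3 and C4 not defined, carried on the catalyst as its iminium ion and drawn in the free form | COc1ccc([C@H]2Oc3cc(OCc4ccccc4)cc(OCc4ccccc4)c3C(O)C2C=O)cc1OCc1ccccc1 | intermediate
8 | (2R)-5,7-bis(benzyloxy)-2-[3-(benzyloxy)-4-methoxyphenyl]-2H-chromene-3-carbaldehyde | COc1ccc([C@H]2Oc3cc(OCc4ccccc4)cc(OCc4ccccc4)c3C=C2C=O)cc1OCc1ccccc1 | intermediate
9 | (2S)-5,7-bis(benzyloxy)-2-[3-(benzyloxy)-4-methoxyphenyl]-2H-chromene | COc1ccc([C@H]2Oc3cc(OCc4ccccc4)cc(OCc4ccccc4)c3C=C2)cc1OCc1ccccc1 | intermediate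
10 | 2,3-trans-{5,7-bis(benzyloxy)-2-[3-(benzyloxy)-4-methoxyphenyl]chroman-3-yl}borane, drawn as the monoalkylborane | COc1ccc([C@H]2Oc3cc(OCc4ccccc4)cc(OCc4ccccc4)c3C[C@@H]2B)cc1OCc1ccccc1 | intermediate
11 | (2R,3S)-5,7-bis(benzyloxy)-2-[3-(benzyloxy)-4-methoxyphenyl]chroman-3-ol | COc1ccc([C@H]2Oc3cc(OCc4ccccc4)cc(OCc4ccccc4)c3C[C@@H]2O)cc1OCc1ccccc1 | intermediate
12 | 4'-O-methyl-(+)-catechin, (2R,3S)-2-(3-hydroxy-4-methoxyphenyl)chromane-3,5,7-triol | COc1ccc([C@H]2Oc3cc(O)cc(O)c3C[C@@H]2O)cc1O | intermediate
13 | (+)-fustin, (2R,3R)-2-(3,4-dihydroxyphenyl)-3,7-dihydroxychroman-4-one | O=C1c2ccc(O)cc2O[C@H](c2ccc(O)c(O)c2)[C@H]1O | starting material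
14 | (+)-mollisacacidin, (2R,3S,4R)-2-(3,4-dihydroxyphenyl)chromane-3,4,7-triol | O[C@@H]1c2ccc(O)cc2O[C@H](c2ccc(O)c(O)c2)[C@H]1O | intermediate
15 | fisetinidol-4-yl cation, 2,3-trans-2-(3,4-dihydroxyphenyl)-3,7-dihydroxychroman-4-ylium | [CH+]1c2ccc(O)cc2O[C@H](c2ccc(O)c(O)c2)[C@H]1O | intermediate
16 | fisetinidol-(4α→8)-4'-O-methyl-(+)-catechin | COc1ccc([C@H]2Oc3c(c(O)cc(O)c3[C@@H]3c4ccc(O)cc4O[C@H](c4ccc(O)c(O)c4)[C@H]3O)C[C@@H]2O)cc1O | intermediate
17 | fisetinidol-(4α→6)-4'-O-methyl-(+)-catechin | COc1ccc([C@H]2Oc3c(c(O)c([C@@H]4c5ccc(O)cc5O[C@H](c5ccc(O)c(O)c5)[C@H]4O)c(O)c3)C[C@@H]2O)cc1O | intermediate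
18 | fisetinidol-(4α→6)-[fisetinidol-(4α→8)]-4'-O-methyl-(+)-catechin | COc1ccc([C@H]2Oc3c(c(O)c([C@@H]4c5ccc(O)cc5O[C@H](c5ccc(O)c(O)c5)[C@H]4O)c(O)c3[C@@H]3c4ccc(O)cc4O[C@H](c4ccc(O)c(O)c4)[C@H]3O)C[C@@H]2O)cc1O | target

Total step count: 8. Longest linear sequence: 6 steps (steps 1, 3, 4, 5, 6, 8; equally steps 2, 3, 4, 5, 6, 8).

Steps most likely to fail

Step 3. The aldol closure onto the electron-rich, doubly ortho-substituted formyl group of 2 may be slow, so that the oxa-Michael adduct reverts and enantioselectivity erodes, or the sequence stalls before dehydration. The fallback sets out from 2 and 5 and comes back at 9, closing ring C at C3=C4 by olefin metathesis instead. Wittig methylenation of 2 (Ph3P=CH2 made from MePPh3Br and KOtBu, THF, 0 °C) would give 3,5-bis(benzyloxy)-2-vinylphenol F1. Reduction of 5 (NaBH4, CeCl3·7H2O, MeOH, 0 °C) would give (E)-3-[3-(benzyloxy)-4-methoxyphenyl]prop-2-en-1-ol F2, and methyl chloroformate with pyridine in CH2Cl2 would convert it into the cinnamyl methyl carbonate F3. F1 would be deprotonated with LiN(SiMe3)2 to lithium 3,5-bis(benzyloxy)-2-vinylphenoxide F4. Branched-selective allylic etherification of F4 with F3 ([Ir(cod)Cl]2, the binaphthol-derived bis(1-phenylethyl)phosphoramidite of the enantiomeric series that leads to the (S)-ether, THF, rt) would give (S)-1,5-bis(benzyloxy)-3-{1-[3-(benzyloxy)-4-methoxyphenyl]prop-2-enyloxy}-2-vinylbenzene F5. Ring-closing metathesis of F5 with the second-generation Grubbs catalyst RuCl2(=CHPh)(H2IMes)(PCy3) in CH2Cl2 at rt would then give 9.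

Step 4. At the temperature needed for CO extrusion the 2H-chromene may undergo reversible electrocyclic ring opening, which would racemize C2, and a rhodium hydride may shift the C3=C4 double bond.

Step 8. Ionization in aqueous acid is reversible, so the second substitution may remain incomplete, interflavanyl bonds may scramble, 14 may self-condense, and C4 epimers may accumulate. The fallback sets out from 14 and 12 and comes back at 18, generating the same cation irreversibly under aprotic, neutral conditions. Thiolysis of 14 (phenylmethanethiol, AcOH, EtOH, rt) would give 4-benzylsulfanylfisetinidol F6 as a mixture of C4 epimers. Activation of F6 (2.5 equiv) with the thiophilic salt AgBF4 in THF at 0 °C in the presence of 12 would then deliver 18.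

Further compounds
F1 | step 3 | 3,5-bis(benzyloxy)-2-vinylphenol | C=Cc1c(O)cc(OCc2ccccc2)cc1OCc1ccccc1
F2 | step 3 | (E)-3-[3-(benzyloxy)-4-methoxyphenyl]prop-2-en-1-ol | COc1ccc(/C=C/CO)cc1OCc1ccccc1
F3 | step 3 | (E)-3-[3-(benzyloxy)-4-methoxyphenyl]prop-2-enyl methyl carbonate | COC(=O)OC/C=C/c1ccc(OC)c(OCc2ccccc2)c1
F4 | step 3 | lithium 3,5-bis(benzyloxy)-2-vinylphenoxide | [Li+].[O-]c1cc(OCc2ccccc2)cc(OCc2ccccc2)c1C=C
F5 | step 3 | (S)-1,5-bis(benzyloxy)-3-{1-[3-(benzyloxy)-4-methoxyphenyl]prop-2-enyloxy}-2-vinylbenzene | COc1ccc([C@H](C=C)Oc2cc(OCc3ccccc3)cc(OCc3ccccc3)c2C=C)cc1OCc1ccccc1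
F6 | step 8 | 4-benzylsulfanylfisetinidol, 2,3-trans-4-(benzylsulfanyl)-2-(3,4-dihydroxyphenyl)chromane-3,7-diol, C4 epimers | C1(SCc2ccccc2)c2ccc(O)cc2O[C@H](c2ccc(O)c(O)c2)[C@H]1O
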